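**Retrosynthetic overview**
The target is a bis-coumarin ether: coumarin A (7-OH, 6-OMe) is joined through an oxygen on its C3 to C7 of coumarin B (6-OMe). In both units the methoxy oxygen sits on C6, the benzo carbon para (through C8a) to the lactone oxygen O1 and ortho to the C7 oxygen; the strategy rests on this.
Last disconnections: the 7-OH of coumarin A comes from an isopropyl ether, and both methyl groups are removed to give a 6,6'-diol.
Key disconnection: both C6–O bonds are made at once by a twofold Elbs persulfate oxidation of the 6,6'-unsubstituted bis-coumarin ether.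
That ether comes from a Perkin–Oglialoro condensation of 2-hydroxy-4-isopropoxybenzaldehyde with (coumarin-7-yloxy)acetic acid, which closes the pyranone of coumarin A with the C3–O ether in place.
Ring order: the benzene rings and the pyranone of coumarin B are bought (umbelliferone, 2,4-dihydroxybenzaldehyde); the pyranone of coumarin A is the only ring formed.

Key step: step 5

Remark: the target has no stereocentre; the alkene geometries written for ring-opened intermediates are those inherited from the lactones and are erased on reclosure. Umbelliferone, tert-butyl bromoacetate and 2,4-dihydroxybenzaldehyde are taken as purchased.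

**Route**

Step 1
Reactants: 1 umbelliferone; 2 tert-butyl bromoacetate
Product: 3 tert-butyl 2-[(2-oxo-2H-chromen-7-yl)oxy]acetate
Conditions: K2CO3, acetone, reflux
Reagents that add atoms: none
Why: Williamson ether synthesis; the acidic 7-OH is the only nucleophile, the α-bromo ester is a reactive SN2 electrophile, and the lactone is inert to K2CO3 in dry acetone.

Step 2
Reactants: 3 tert-butyl 2-[(2-oxo-2H-chromen-7-yl)oxy]acetate
Product: 4 2-[(2-oxo-2H-chromen-7-yl)oxy]acetic acid
Conditions: TFA, CH2Cl2, rt
Reagents that add atoms: none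
Why: Acidolysis of the tert-butyl ester (loss of isobutene) should free the acid without the lactone opening that aqueous saponification would cause.

Step 3
Reactants: 5 2,4-dihydroxybenzaldehyde
Product: 6 2-hydroxy-4-isopropoxybenzaldehyde
Conditions: 2-bromopropane (1.3 equiv), K2CO3 (1.0 equiv), KI (cat.), DMF, 50 °C
Reagents that add atoms: 2-bromopropane, CC(C)Br
Why: Regioselective Williamson etherification; the 4-OH is the more acidic hydroxyl and is not held in the hydrogen bond to the formyl oxygen that masks the 2-OH, so one equivalent of base should direct the isopropyl group to O4.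

Step 4
Reactants: 4 2-[(2-oxo-2H-chromen-7-yl)oxy]acetic acid; 6 2-hydroxy-4-isopropoxybenzaldehyde
Product: 9 7-isopropoxy-3-[(2-oxo-2H-chromen-7-yl)oxy]-2H-chromen-2-one, via mixed acetic anhydride 7 (not isolated), via O-aryl ester 8 (not isolated)
Conditions: Ac2O, Et3N, 120 °C
Reagents that add atoms: none
Why: Perkin–Oglialoro coumarin synthesis; the acid is activated as its mixed anhydride and acylates the phenol of 6, and the aryloxy-activated CH2 of the ester then undergoes Et3N-mediated intramolecular aldol condensation with the ortho formyl group and dehydration, closing the pyranone of coumarin A with the C3 aryl ether in place.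

Step 5
Reactants: 9 7-isopropoxy-3-[(2-oxo-2H-chromen-7-yl)oxy]-2H-chromen-2-one
Product: 13 6-hydroxy-3-[(6-hydroxy-2-oxo-2H-chromen-7-yl)oxy]-7-isopropoxy-2H-chromen-2-one, via ring-opened tetrasodium salt 10 (not isolated), via ring-opened bis(aryl sulfate) 11 (not isolated), via relactonized bis(aryl sulfate) 12 (not isolated)
Conditions: 10% aq. NaOH, 60 °C; then K2S2O8 (2.4 equiv), 10–20 °C, dark, 24 h; HCl to pH 3, EtOAc wash; aqueous phase, 2 M HCl, 90 °C
Reagents that add atoms: potassium peroxodisulfate K2S2O8, [K+].[K+].[O-]S(=O)(=O)OOS(=O)(=O)[O-] (both new C6 oxygens); NaOH, [Na+].[OH-] (its oxygen enters the carboxylates on ring opening and can remain in the lactone carbonyls after reclosure)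
Why: In the alkaline solution both lactones are open, and each phenoxide (the former O1) pushes electron density to its para carbon, which displaces sulfate from a peroxide oxygen of S2O8(2−); tautomerization gives the aryl sulfate, so the C6–O bonds of coumarin A and coumarin B are both made and the sulfate groups shield the new oxygens from further oxidation. The closest known reaction is the Elbs persulfate oxidation of coumarin and of 7-alkoxycoumarins to their 6-hydroxy derivatives, here run on two such units in one molecule. No ring is made net: on acidification each cis-2-hydroxycinnamic acid recloses its own pyranone by 6-exo-trig attack of the phenol on the carboxyl carbon, and warm dilute HCl then hydrolyses the two aryl sulfates at sulfur. No stereocentre is formed, and the cis alkene geometry needed for reclosure is inherited from the lactones and kept by working cold and in the dark. The step needs para (C6) instead of ortho (C8) attack in both rings; this is the inherent preference of the Elbs reaction, and C6 is further activated by the ortho C7 oxygen while C8 is crowded between two oxygens. The isopropyl ether and the C3 enol aryl ether have no bond that aqueous base or dilute acid cleaves, and mono-oxidized material recovered after hydrolysis can be returned to the same conditions.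

Step 6
Reactants: 13 6-hydroxy-3-[(6-hydroxy-2-oxo-2H-chromen-7-yl)oxy]-7-isopropoxy-2H-chromen-2-one
Product: 14 7-isopropoxy-6-methoxy-3-[(6-methoxy-2-oxo-2H-chromen-7-yl)oxy]-2H-chromen-2-one
Conditions: MeI (excess), K2CO3, acetone, reflux
Reagents that add atoms: iodomethane, CI
Why: Williamson O-methylation of the two C6 phenols, the only acidic groups left; the lactones, the isopropyl ether and the C3 enol ether are inert to K2CO3 in dry acetone.

Step 7
Reactants: 14 7-isopropoxy-6-methoxy-3-[(6-methoxy-2-oxo-2H-chromen-7-yl)oxy]-2H-chromen-2-one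
Product: 16 7-hydroxy-6-methoxy-3-[(6-methoxy-2-oxo-2H-chromen-7-yl)oxy]-2H-chromen-2-one, via aryl dichloroborinate 15 (not isolated)
Conditions: BCl3 (4 equiv), CH2Cl2, −78 → 0 °C; then H2O
Reagents that add atoms: none
Why: Lewis-acid ether cleavage; BCl3 binds the ether oxygen and the secondary isopropyl group leaves as 2-chloropropane (SN1-like) far faster than a methyl group is displaced, so at or below 0 °C both methyl ethers, the C3 aryl ether and the lactones should survive, and water hydrolyses the borinate to the free 7-OH.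

**Compound list**

1 | umbelliferone (7-hydroxy-2H-chromen-2-one) | O=c1ccc2ccc(O)cc2o1 | starting material
2 | tert-butyl bromoacetate | CC(C)(C)OC(=O)CBr | starting material
3 | tert-butyl 2-[(2-oxo-2H-chromen-7-yl)oxy]acetate | CC(C)(C)OC(=O)COc1ccc2ccc(=O)oc2c1 | intermediate
4 | 2-[(2-oxo-2H-chromen-7-yl)oxy]acetic acid | OC(=O)COc1ccc2ccc(=O)oc2c1 | intermediate
5 | 2,4-dihydroxybenzaldehyde | O=Cc1ccc(O)cc1O | starting material
6 | 2-hydroxy-4-isopropoxybenzaldehyde | CC(C)Oc1ccc(C=O)c(O)c1 | intermediate
7 | acetic 2-[(2-oxo-2H-chromen-7-yl)oxy]acetic anhydride (mixed anhydride of 4; not isolated) | CC(=O)OC(=O)COc1ccc2ccc(=O)oc2c1 | intermediate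
8 | 2-formyl-5-isopropoxyphenyl 2-[(2-oxo-2H-chromen-7-yl)oxy]acetate (not isolated) | CC(C)Oc1ccc(C=O)c(OC(=O)COc2ccc3ccc(=O)oc3c2)c1 | intermediate
9 | 7-isopropoxy-3-[(2-oxo-2H-chromen-7-yl)oxy]-2H-chromen-2-one | CC(C)Oc1ccc2cc(Oc3ccc4ccc(=O)oc4c3)c(=O)oc2c1 | intermediate
10 | tetrasodium (E)-2-{4-[(Z)-2-carboxylatoethenyl]-3-oxidophenoxy}-3-(4-isopropoxy-2-oxidophenyl)prop-2-enoate (both lactones of 9 open; not isolated) | [Na+].[Na+].[Na+].[Na+].[O-]C(=O)/C(Oc1cc([O-])c(/C=C\C([O-])=O)cc1)=C\c1ccc(OC(C)C)cc1[O-] | intermediate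
11 | tetrasodium dipotassium (E)-2-{4-[(Z)-2-carboxylatoethenyl]-5-oxido-2-(sulfonatooxy)phenoxy}-3-[4-isopropoxy-2-oxido-5-(sulfonatooxy)phenyl]prop-2-enoate (not isolated) | [Na+].[Na+].[Na+].[Na+].[K+].[K+].[O-]C(=O)/C(Oc1cc([O-])c(/C=C\C([O-])=O)cc1OS(=O)(=O)[O-])=C\c1cc(OS(=O)(=O)[O-])c(OC(C)C)cc1[O-] | intermediate
12 | dipotassium 7-isopropoxy-2-oxo-3-{[2-oxo-6-(sulfonatooxy)-2H-chromen-7-yl]oxy}-2H-chromen-6-yl sulfate (not isolated) | CC(C)Oc1cc2oc(=O)c(Oc3cc4oc(=O)ccc4cc3OS(=O)(=O)[O-])cc2cc1OS(=O)(=O)[O-].[K+].[K+] | intermediate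
13 | 6-hydroxy-3-[(6-hydroxy-2-oxo-2H-chromen-7-yl)oxy]-7-isopropoxy-2H-chromen-2-one | CC(C)Oc1cc2oc(=O)c(Oc3cc4oc(=O)ccc4cc3O)cc2cc1O | intermediate
14 | 7-isopropoxy-6-methoxy-3-[(6-methoxy-2-oxo-2H-chromen-7-yl)oxy]-2H-chromen-2-one | CC(C)Oc1cc2oc(=O)c(Oc3cc4oc(=O)ccc4cc3OC)cc2cc1OC | intermediate
15 | 7-[(dichloroboranyl)oxy]-6-methoxy-3-[(6-methoxy-2-oxo-2H-chromen-7-yl)oxy]-2H-chromen-2-one (not isolated) | ClB(Cl)Oc1cc2oc(=O)c(Oc3cc4oc(=O)ccc4cc3OC)cc2cc1OC | intermediate
16 | 7-hydroxy-6-methoxy-3-[(6-methoxy-2-oxo-2H-chromen-7-yl)oxy]-2H-chromen-2-one (CNP0312919.0) | COc1cc2cc(Oc3cc4oc(=O)ccc4cc3OC)c(=O)oc2cc1O | target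

**Step count**
Total: 7 steps. Longest linear sequence: 6 steps (steps 1, 2, 4, 5, 6, 7 from umbelliferone).

**Steps most likely to fail**

Step 5. The second oxidation may stall at the mono-sulfates, attack may go ortho (C8) in one ring, persulfate may degrade the electron-rich enol-ether alkene of opened coumarin A, and cis-to-trans isomerization of an opened cinnamate would block reclosure. The fallback brings both C6 oxygens in with the building blocks; it sets out from 6 and 2 and comes back at 14. Bromination of 6 para to the hydroxyl (Br2, AcOH, rt) should give 5-bromo-2-hydroxy-4-isopropoxybenzaldehyde F1, and copper-catalysed methoxylation (NaOMe, CuBr, DMF/MeOH, 110 °C) should turn it into 2-hydroxy-4-isopropoxy-5-methoxybenzaldehyde F2. In parallel, commercial scopoletin (COc1cc2ccc(=O)oc2cc1O) is alkylated with 2 (K2CO3, acetone) to tert-butyl 2-[(6-methoxy-2-oxo-2H-chromen-7-yl)oxy]acetate F3 and unmasked with TFA to 2-[(6-methoxy-2-oxo-2H-chromen-7-yl)oxy]acetic acid F4. Perkin–Oglialoro condensation of F2 with F4 (Ac2O, Et3N, 120 °C) runs through acetic 2-[(6-methoxy-2-oxo-2H-chromen-7-yl)oxy]acetic anhydride F5 and 2-formyl-5-isopropoxy-4-methoxyphenyl 2-[(6-methoxy-2-oxo-2H-chromen-7-yl)oxy]acetate F6 (neither isolated) and should give 14 directly.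

Step 4. Acetate itself may undergo the Perkin reaction (giving a 3-unsubstituted coumarin), O-acetylation of 6 may outrun acylation by the mixed anhydride, and the hot basic anhydride medium may cause tarring. The fallback builds the pyranone of coumarin A on resorcinol by an enaminoate condensation; it sets out from 1 and comes back at 9. Alkylation of 1 with methyl bromoacetate (COC(=O)CBr; K2CO3, acetone) gives methyl 2-[(2-oxo-2H-chromen-7-yl)oxy]acetate F7. tert-Butoxybis(dimethylamino)methane (CC(C)(C)OC(N(C)C)N(C)C; toluene, 100 °C) should convert it into methyl (Z)-3-(dimethylamino)-2-[(2-oxo-2H-chromen-7-yl)oxy]prop-2-enoate F8, whose alkene geometry is immaterial. Heating F8 with resorcinol (Oc1cccc(O)c1) in AcOH should give, through C-arylation with loss of dimethylamine to methyl (E)-3-(2,4-dihydroxyphenyl)-2-[(2-oxo-2H-chromen-7-yl)oxy]prop-2-enoate F9 (not isolated) and lactonization with loss of methanol, 7-hydroxy-3-[(2-oxo-2H-chromen-7-yl)oxy]-2H-chromen-2-one F10. O-Isopropylation (2-bromopropane, K2CO3, DMF, 60 °C) then returns to 9.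

Step 3. The secondary bromide reacts slowly and partly eliminates, and forcing the reaction may lead to alkylation of the 2-OH as well, so conversion or regioselectivity may be poor. The fallback moves the selectivity from the alkylation to a chelation-controlled dealkylation; it sets out from 5 and comes back at 6. Exhaustive alkylation (excess 2-bromopropane, K2CO3, DMF, 80 °C) gives 2,4-diisopropoxybenzaldehyde F11. BCl3 (1.1 equiv, CH2Cl2, −78 → 0 °C) binds the formyl oxygen and should cleave only the ortho isopropyl ether, through the chelated 2-[(dichloroboranyl)oxy]-4-isopropoxybenzaldehyde F12 (not isolated), and aqueous work-up returns 6.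

**Further compounds**
F1 | step 5 | 5-bromo-2-hydroxy-4-isopropoxybenzaldehyde | CC(C)Oc1cc(O)c(C=O)cc1Br
F2 | step 5 | 2-hydroxy-4-isopropoxy-5-methoxybenzaldehyde | CC(C)Oc1cc(O)c(C=O)cc1OC
F3 | step 5 | tert-butyl 2-[(6-methoxy-2-oxo-2H-chromen-7-yl)oxy]acetate | CC(C)(C)OC(=O)COc1cc2oc(=O)ccc2cc1OC
F4 | step 5 | 2-[(6-methoxy-2-oxo-2H-chromen-7-yl)oxy]acetic acid | OC(=O)COc1cc2oc(=O)ccc2cc1OC
F5 | step 5 | acetic 2-[(6-methoxy-2-oxo-2H-chromen-7-yl)oxy]acetic anhydride | CC(=O)OC(=O)COc1cc2oc(=O)ccc2cc1OC
F6 | step 5 | 2-formyl-5-isopropoxy-4-methoxyphenyl 2-[(6-methoxy-2-oxo-2H-chromen-7-yl)oxy]acetate | CC(C)Oc1cc(OC(=O)COc2cc3oc(=O)ccc3cc2OC)c(C=O)cc1OC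
F7 | step 4 | methyl 2-[(2-oxo-2H-chromen-7-yl)oxy]acetate | COC(=O)COc1ccc2ccc(=O)oc2c1
F8 | step 4 | methyl (Z)-3-(dimethylamino)-2-[(2-oxo-2H-chromen-7-yl)oxy]prop-2-enoate | COC(=O)/C(Oc1ccc2ccc(=O)oc2c1)=C/N(C)C
F9 | step 4 | methyl (E)-3-(2,4-dihydroxyphenyl)-2-[(2-oxo-2H-chromen-7-yl)oxy]prop-2-enoate | COC(=O)/C(Oc1ccc2ccc(=O)oc2c1)=C\c1ccc(O)cc1O
F10 | step 4 | 7-hydroxy-3-[(2-oxo-2H-chromen-7-yl)oxy]-2H-chromen-2-one | Oc1ccc2cc(Oc3ccc4ccc(=O)oc4c3)c(=O)oc2c1
F11 | step 3 | 2,4-diisopropoxybenzaldehyde | CC(C)Oc1ccc(C=O)c(OC(C)C)c1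
F12 | step 3 | 2-[(dichloroboranyl)oxy]-4-isopropoxybenzaldehyde | CC(C)Oc1ccc(C=O)c(OB(Cl)Cl)c1
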